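Halimane numbering: ring A = C1–C5 and C10, ring B = C5–C10. In ring A the chain C18/C19–C4–C5–C10=C1 is a γ,δ-unsaturated carbonyl array. Its ends C1 and C4 are already bridged by C2–C3, so it is the retron of a Claisen rearrangement of a 2-alkenyl-3,4-dihydro-2H-pyran.
Cuts, in retrosynthetic order: O-acetyl; C19 raised from CH3 to CHO; C4–C5 (retro-[3,3], C19 returned to an oxygen on C1); C4–C19 (formylation); C1–C10 and C1–C2 (carbonylative coupling); C13=C14 (olefination); C9–C11 (Michael addition); C8–C17 (conjugate addition).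
Forward: ring B comes ready-made from (R)-carvone and the side chain is grown on C9. A temporary lactone and then a temporary dihydropyran are built on C10, and ring A closes last as the dihydropyran opens.
Stereochemistry: the carvone stereocentre steers C8 and then C9 and is then excised. A catalyst-controlled ketone reduction sets a sacrificial (1S) carbinol, which the [3,3] shift relays to C5 and quaternary C4. The olefination sets 13E.
The boat transition state puts the migrating carbon cis to C6. That carbon is therefore the future C19 methyl (helper oxidation level CHO), and the C18 carboxyl rides on the enol ether as its methyl ester.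

Key step: step 12

Assumption: the SMILES is read as (4S,5S,8R,9S,13E), the 15-O-acetate of ent-halimic acid. In the usual drawing H5, C18 and C11 lie on the β face and C17, C19 and C20 on the α face.
Abbreviation: RB = (5R,6S)-6-[(3E)-5-(tert-butyldimethylsilyloxy)-3-methylpent-3-en-1-yl]-5,6-dimethylcyclohex-1-en-1-yl, which is ring B with its side chain, bonded through C10.

Step 1
Reactants: 1 (R)-(−)-carvone
Product: 2 {[(3R,5R)-2,3-dimethyl-5-(prop-1-en-2-yl)cyclohex-1-en-1-yl]oxy}trimethylsilane
Conditions: MeMgBr, CuBr·SMe2 (10 mol %), Me3SiCl, DMPU, THF, −78 to −40 °C; Et3N, cold aq NaHCO3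
Reagents that add atoms: methylmagnesium bromide C[Mg]Br; chlorotrimethylsilane C[Si](C)(C)Cl
Why: Copper-catalysed conjugate addition with in situ silyl trapping, in which methyl adds axially and anti to the isopropenyl group to set C8 (R), and the silyl ether fixes the tetrasubstituted C9=C10 enolate regiochemistry.

Step 2
Reactants: 2 silyl enol ether from step 1; 3 methyl vinyl ketone
Product: 5 (2S,3R,5R)-2,3-dimethyl-2-(3-oxobutyl)-5-(prop-1-en-2-yl)cyclohexan-1-one, via adduct silyl enol ether 4 (not isolated)
Conditions: Ph3CSbCl6 (5 mol %), CH2Cl2, −78 °C; then 1 M HCl, THF, 0 °C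
Reagents that add atoms: methyl vinyl ketone (3) C=CC(C)=O
Why: Mukaiyama–Michael addition, in which the acceptor reaches C9 along the axial trajectory anti to the pseudoaxial C8 methyl, so C11 ends trans to C17, the two methyl groups end cis, and quaternary C9 is (S).

Step 3
Reactants: 5 isopropenyl diketone
Product: 7 (2S,3R)-2,3-dimethyl-2-(3-oxobutyl)cyclohexan-1-one, via methoxy hydroperoxide 6 (not isolated)
Conditions: O3, MeOH, −78 °C; then PhSH, FeSO4·7H2O, −78 °C to rt
Reagents that add atoms: none
Why: Hydrodealkenylation, in which ozonolysis in methanol gives the α-methoxy hydroperoxide, divalent iron cleaves its O–O bond, the alkoxy radical loses methyl acetate by β-scission and the secondary C6 radical takes hydrogen from the thiol, so the spent control element leaves without touching C8 or C9.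

Step 4
Reactants: 7 diketone; 8 triethyl phosphonoacetate
Product: 9 ethyl (2E)-5-[(1S,2R)-1,2-dimethyl-6-oxocyclohexyl]-3-methylpent-2-enoate
Conditions: (EtO)2P(O)CH2CO2Et (slight excess over NaH), NaH, THF, 0 to 50 °C; chromatographic removal of the Z isomer
Reagents that add atoms: triethyl phosphonoacetate (8) CCOC(=O)CP(=O)(OCC)OCC
Why: Horner–Wadsworth–Emmons olefination, which should take only the open methyl ketone because the ring ketone is shielded by quaternary C9, should place the ester trans to the larger CH2 branch (13E), and leaves no free base to start an aldol reaction of the 1,5-diketone.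

Step 5
Reactants: 9 keto enoate
Product: 11 ethyl (2E)-5-[(1S,6R)-1,6-dimethyl-2-(trifluoromethylsulfonyloxy)cyclohex-2-en-1-yl]-3-methylpent-2-enoate, via potassium enolate 10 (not isolated)
Conditions: KN(SiMe3)2, THF, −78 °C; PhNTf2, −78 to 0 °C
Reagents that add atoms: N-phenylbis(trifluoromethanesulfonimide) O=S(=O)(N(c1ccccc1)S(=O)(=O)C(F)(F)F)C(F)(F)F
Why: Kinetic enolisation and O-triflation, in which the ketone can enolise only toward C5 and its α-hydrogens are removed faster than the γ-hydrogens of the enoate, so the C5=C10 alkene is placed and the ketone is masked against the next reduction.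

Step 6
Reactants: 11 alkenyl triflate ester
Product: 12 (5R,6S)-6-[(3E)-5-hydroxy-3-methylpent-3-en-1-yl]-5,6-dimethylcyclohex-1-en-1-yl trifluoromethanesulfonate
Conditions: i-Bu2AlH, CH2Cl2, −78 °C; aq KNaC4H4O6
Reagents that add atoms: none
Why: 1,2-Reduction of an enoate to the allylic alcohol with a dialkylaluminium hydride, which alkenyl triflates tolerate and which leaves the alkene geometry unchanged.

Step 7
Reactants: 12 allylic alcohol
Product: 13 RB trifluoromethanesulfonate (the tert-butyldimethylsilyl ether of 12)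
Conditions: t-BuMe2SiCl, imidazole, CH2Cl2, rt
Reagents that add atoms: tert-butyldimethylsilyl chloride CC(C)(C)[Si](C)(C)Cl
Why: Standard silylation of a primary alcohol, giving an ether that should withstand palladium catalysis, amide bases, methoxide and heat.

Step 8
Reactants: 13 alkenyl triflate; 14 (4-ethoxy-4-oxobutyl)zinc bromide
Product: 15 ethyl 5-oxo-5-RB-pentanoate
Conditions: CO (1 atm), Pd(PPh3)4 (5 mol %), THF/NMP, 50 °C
Reagents that add atoms: (4-ethoxy-4-oxobutyl)zinc bromide (14) CCOC(=O)CCC[Zn]Br; carbon monoxide [C-]#[O+]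
Why: Carbonylative Negishi coupling, in which zerovalent palladium inserts into the C10–O bond, CO insertion gives the acylpalladium species, and the ester-tolerant alkylzinc delivers C2–C4 and C18, so C1 and the whole ring A chain arrive in one operation.

Step 9
Reactants: 15 enone ester
Product: 17 (6S)-6-RB-oxan-2-one, via hydroxy ester 16 (not isolated)
Conditions: (R)-Me-CBS [(3aR)-1-methyl-3,3-diphenyltetrahydro-1H,3H-pyrrolo[1,2-c][1,3,2]oxazaborole, 20 mol %], catecholborane, toluene, −78 °C; MeOH, aq NaHCO3; crude 16, pyridinium p-toluenesulfonate (10 mol %), toluene, 60 °C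
Reagents that add atoms: none
Why: Corey–Bakshi–Shibata reduction, in which the (R)-oxazaborolidine treats the cyclohexenyl group as the large and the CH2 chain as the small substituent to give the (1S) alcohol under catalyst control, and mild acid then closes the δ-lactone by acyl substitution that leaves the C1–O bond untouched.

Step 10
Reactants: 17 δ-lactone
Product: 20 (3E,6S)-3-(methoxymethylidene)-6-RB-oxan-2-one, via lactone lithium enolate 18 (not isolated), via formyl lactone lithium salt 19 (not isolated)
Conditions: LiN(i-Pr)2, THF, −78 °C; HCO2Me, −78 to 0 °C; Me2SO4, DMPU, 0 °C to rt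
Reagents that add atoms: methyl formate COC=O; dimethyl sulfate COS(=O)(=O)OC
Why: Claisen condensation of the lactone enolate with a formate, followed by O-methylation of the formyl enolate with a hard electrophile, the standard entry to β-methoxyacrylates, which brings in C19, touches no stereocentre and gives an alkene whose geometry is of no consequence.

Step 11
Reactants: 20 methoxymethylidene lactone
Product: 22 methyl (2S)-2-RB-3,4-dihydro-2H-pyran-5-carboxylate, via ring-opened sodium alkoxide 21 (not isolated)
Conditions: NaOMe (20 mol %), dry THF, 0 °C to rt; pH 7 buffer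
Reagents that add atoms: none
Why: Proposed new method: methoxide should open the lactone of 20 at C18 by transesterification, the freed C1 alkoxide 21 should add to C19 of the β-methoxyacrylate (6-endo-trig) and expel methoxide again, so a catalytic amount of base isomerises 20 to the more stable open-chain ester with an endocyclic enol ether 22 while the C1–O bond, and hence (1S), is never broken; the closest known reaction types are the acid-catalysed acyl-lactone rearrangement of α-formyl lactones to dihydropyran-5-carboxylates and the base-catalysed alkoxy exchange of β-alkoxyacrylates by addition–elimination, and base is chosen because acid could ionise the allylic C1–O bond.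

Step 12
Reactants: 22 2-alkenyl-dihydropyran ester
Product: 23 methyl (4S,5S,8R,9S,13E)-15-(tert-butyldimethylsilyloxy)-19-oxo-ent-halima-1(10),13-dien-18-oate (CHO α and cis to C6; CO2Me β and cis to H5)
Conditions: o-dichlorobenzene (degassed), 2,6-di-tert-butyl-4-methylphenol (trace), base-washed sealed tube, 200–220 °C
Reagents that add atoms: none
Why: On heating, the allyl vinyl ether C4=C19–O–C1–C10=C5 of 22 should undergo a concerted suprafacial [3,3] shift in which O–C1 breaks, C4–C5 forms and C1=C10 and C19=O appear, so the six-membered heterocycle is exchanged for carbocyclic ring A, closed at the C4–C5 bond. The closest known reaction type is the thermal Claisen rearrangement of 2-alkenyl-3,4-dihydro-2H-pyrans to cyclohex-3-enecarbaldehydes, which also builds quaternary carbons from 5-substituted dihydropyrans. Because C1 and C4 stay tied by C2–C3, only a boat-shaped, bicyclo[2.2.2]octane-like transition state is open, with C2 inside (cis to C5) and H1 turned toward C9. C5 is controlled by the (1S) carbinol centre: oxygen leaves and C4 arrives on the same α face of the C5=C10–C1 allyl unit, which puts H5 β and trans to C20 whatever the inherent bias of ring B. C4 is controlled by the ring-locked enol ether geometry and the boat: the migrating carbon C19 ends cis to C6 (α) and the ester C18 cis to H5 (β), which is why C19 travels as the aldehyde and C18 as the ester. The step needs the pericyclic path to win over ionisation or retro-hetero-Diels–Alder cleavage, which a non-polar acid-free medium should secure, and it is helped because only the small C19–H, not an oxygen substituent, has to lie over C9 of ring B.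

Step 13
Reactants: 23 aldehyde ester
Product: 24 (E)-tosylhydrazone of 23 at C19
Conditions: TsNHNH2, EtOH, 50 °C
Reagents that add atoms: p-toluenesulfonyl hydrazide Cc1ccc(cc1)S(=O)(=O)NN
Why: Condensation of an aldehyde with a sulfonyl hydrazide under neutral conditions, which should be faster than deformylation and, since the sulfonamide nitrogen is a poor nucleophile, should not cyclise onto the hindered ester.

Step 14
Reactants: 24 tosylhydrazone
Product: 27 methyl (4S,5S,8R,9S,13E)-15-(tert-butyldimethylsilyloxy)-ent-halima-1(10),13-dien-18-oate, via N-boryl tosylhydrazide 25 (not isolated), via monoalkyl diazene 26 (not isolated)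
Conditions: catecholborane, CHCl3, −10 °C to rt; then NaOAc·3H2O, reflux
Reagents that add atoms: none
Why: Mild Wolff–Kishner-type deoxygenation, in which hydroboration of the C=N bond, acetate-induced loss of sulfinate and loss of nitrogen from the diazene turn C19 into the methyl group, while the ester, the silyl ether and both trisubstituted alkenes are inert to catecholborane at these temperatures.

Step 15
Reactants: 27 methyl ester
Product: 28 (4S,5S,8R,9S,13E)-15-(tert-butyldimethylsilyloxy)-ent-halima-1(10),13-dien-18-oic acid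
Conditions: NaSEt, DMF, 100 °C; cold dilute HCl
Reagents that add atoms: none
Why: SN2 dealkylation of a hindered methyl ester by thiolate, which attacks the O-methyl carbon and so bypasses the neopentyl-type shielding of the C18 carbonyl group.

Step 16
Reactants: 28 silyl ether acid
Product: 29 ent-halimic acid [(4S,5S,8R,9S,13E)-15-hydroxy-ent-halima-1(10),13-dien-18-oic acid]
Conditions: Bu4NF, THF, rt
Reagents that add atoms: none
Why: Fluoride cleavage of a primary silyl ether, which touches neither the alkenes nor any stereocentre.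

Step 17
Reactants: 29 ent-halimic acid
Product: 30 target, (4S,5S,8R,9S,13E)-15-acetoxy-ent-halima-1(10),13-dien-18-oic acid
Conditions: Ac2O, pyridine, DMAP (cat.), CH2Cl2, 0 °C to rt; then aq NaHCO3/THF
Reagents that add atoms: acetic anhydride CC(=O)OC(C)=O
Why: Acetylation of the primary allylic alcohol, in which any mixed anhydride formed at the hindered C18 acid is hydrolysed back during the aqueous treatment.

Compound list
1 | (R)-(−)-carvone | CC1=CC[C@@H](C(C)=C)CC1=O | starting material
2 | {[(3R,5R)-2,3-dimethyl-5-(prop-1-en-2-yl)cyclohex-1-en-1-yl]oxy}trimethylsilane | CC1=C(O[Si](C)(C)C)C[C@H](C(C)=C)C[C@H]1C | intermediate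
3 | methyl vinyl ketone | C=CC(C)=O | starting material
4 | trimethylsilyl enol ether of the methyl ketone of 5 (enol ether geometry not defined) | CC(O[Si](C)(C)C)=CC[C@]1(C)C(=O)C[C@H](C(C)=C)C[C@H]1C | intermediate
5 | (2S,3R,5R)-2,3-dimethyl-2-(3-oxobutyl)-5-(prop-1-en-2-yl)cyclohexan-1-one | CC(=O)CC[C@]1(C)C(=O)C[C@H](C(C)=C)C[C@H]1C | intermediate
6 | (2S,3R,5R)-5-(1-hydroperoxy-1-methoxyethyl)-2,3-dimethyl-2-(3-oxobutyl)cyclohexan-1-one (epimers at the peroxy carbon) | CC(=O)CC[C@]1(C)C(=O)C[C@H](C(C)(OC)OO)C[C@H]1C | intermediate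
7 | (2S,3R)-2,3-dimethyl-2-(3-oxobutyl)cyclohexan-1-one | CC(=O)CC[C@]1(C)C(=O)CCC[C@H]1C | intermediate
8 | triethyl phosphonoacetate | CCOC(=O)CP(=O)(OCC)OCC | starting material
9 | ethyl (2E)-5-[(1S,2R)-1,2-dimethyl-6-oxocyclohexyl]-3-methylpent-2-enoate | CCOC(=O)/C=C(\C)CC[C@]1(C)C(=O)CCC[C@H]1C | intermediate
10 | potassium C5=C10 enolate of 9 | CCOC(=O)/C=C(\C)CC[C@]1(C)C([O-])=CCC[C@H]1C.[K+] | intermediate
11 | ethyl (2E)-5-[(1S,6R)-1,6-dimethyl-2-(trifluoromethylsulfonyloxy)cyclohex-2-en-1-yl]-3-methylpent-2-enoate | CCOC(=O)/C=C(\C)CC[C@]1(C)C(OS(=O)(=O)C(F)(F)F)=CCC[C@H]1C | intermediate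
12 | (5R,6S)-6-[(3E)-5-hydroxy-3-methylpent-3-en-1-yl]-5,6-dimethylcyclohex-1-en-1-yl trifluoromethanesulfonate | OC/C=C(\C)CC[C@]1(C)C(OS(=O)(=O)C(F)(F)F)=CCC[C@H]1C | intermediate
13 | RB trifluoromethanesulfonate | CC(C)(C)[Si](C)(C)OC/C=C(\C)CC[C@]1(C)C(OS(=O)(=O)C(F)(F)F)=CCC[C@H]1C | intermediate
14 | (4-ethoxy-4-oxobutyl)zinc bromide | CCOC(=O)CCC[Zn]Br | starting material
15 | ethyl 5-oxo-5-RB-pentanoate | CC(C)(C)[Si](C)(C)OC/C=C(\C)CC[C@]1(C)C(=CCC[C@H]1C)C(=O)CCCC(=O)OCC | intermediate
16 | ethyl (5S)-5-hydroxy-5-RB-pentanoate | CC(C)(C)[Si](C)(C)OC/C=C(\C)CC[C@]1(C)C(=CCC[C@H]1C)[C@@H](O)CCCC(=O)OCC | intermediate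
17 | (6S)-6-RB-oxan-2-one | CC(C)(C)[Si](C)(C)OC/C=C(\C)CC[C@]1(C)C(=CCC[C@H]1C)[C@@H]2CCCC(=O)O2 | intermediate
18 | lithium enolate of 17 | CC(C)(C)[Si](C)(C)OC/C=C(\C)CC[C@]1(C)C(=CCC[C@H]1C)[C@@H]2CCC=C([O-])O2.[Li+] | intermediate
19 | lithium salt of (6S)-3-(hydroxymethylidene)-6-RB-oxan-2-one | CC(C)(C)[Si](C)(C)OC/C=C(\C)CC[C@]1(C)C(=CCC[C@H]1C)[C@@H]2CCC(=C[O-])C(=O)O2.[Li+] | intermediate
20 | (3E,6S)-3-(methoxymethylidene)-6-RB-oxan-2-one | CC(C)(C)[Si](C)(C)OC/C=C(\C)CC[C@]1(C)C(=CCC[C@H]1C)[C@@H]2CC/C(=C\OC)C(=O)O2 | intermediate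
21 | sodium alkoxide of methyl (2E,5S)-5-hydroxy-2-(methoxymethylidene)-5-RB-pentanoate | CC(C)(C)[Si](C)(C)OC/C=C(\C)CC[C@]1(C)C(=CCC[C@H]1C)[C@@H]([O-])CC/C(=C\OC)C(=O)OC.[Na+] | intermediate
22 | methyl (2S)-2-RB-3,4-dihydro-2H-pyran-5-carboxylate | CC(C)(C)[Si](C)(C)OC/C=C(\C)CC[C@]1(C)C(=CCC[C@H]1C)[C@@H]2CCC(C(=O)OC)=CO2 | intermediate
23 | methyl (4S,5S,8R,9S,13E)-15-(tert-butyldimethylsilyloxy)-19-oxo-ent-halima-1(10),13-dien-18-oate | CC(C)(C)[Si](C)(C)OC/C=C(\C)CC[C@]1(C)C2=CCC[C@](C=O)(C(=O)OC)[C@H]2CC[C@H]1C | intermediate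
24 | C19 (E)-tosylhydrazone of 23 | CC(C)(C)[Si](C)(C)OC/C=C(\C)CC[C@]1(C)C2=CCC[C@](/C=N/NS(=O)(=O)c3ccc(C)cc3)(C(=O)OC)[C@H]2CC[C@H]1C | intermediate
25 | N-(1,3,2-benzodioxaborol-2-yl) tosylhydrazide from hydride addition to 24 | CC(C)(C)[Si](C)(C)OC/C=C(\C)CC[C@]1(C)C2=CCC[C@](CN(B3Oc4ccccc4O3)NS(=O)(=O)c5ccc(C)cc5)(C(=O)OC)[C@H]2CC[C@H]1C | intermediate
26 | C19 monoalkyl diazene | CC(C)(C)[Si](C)(C)OC/C=C(\C)CC[C@]1(C)C2=CCC[C@](CN=N)(C(=O)OC)[C@H]2CC[C@H]1C | intermediate
27 | methyl (4S,5S,8R,9S,13E)-15-(tert-butyldimethylsilyloxy)-ent-halima-1(10),13-dien-18-oate | CC(C)(C)[Si](C)(C)OC/C=C(\C)CC[C@]1(C)C2=CCC[C@](C)(C(=O)OC)[C@H]2CC[C@H]1C | intermediate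
28 | (4S,5S,8R,9S,13E)-15-(tert-butyldimethylsilyloxy)-ent-halima-1(10),13-dien-18-oic acid | CC(C)(C)[Si](C)(C)OC/C=C(\C)CC[C@]1(C)C2=CCC[C@](C)(C(=O)O)[C@H]2CC[C@H]1C | intermediate
29 | ent-halimic acid | OC/C=C(\C)CC[C@]1(C)C2=CCC[C@](C)(C(=O)O)[C@H]2CC[C@H]1C | intermediate
30 | (4S,5S,8R,9S,13E)-15-acetoxy-ent-halima-1(10),13-dien-18-oic acid | CC(=O)OC/C=C(\C)CC[C@]1(C)C2=CCC[C@](C)(C(=O)O)[C@H]2CC[C@H]1C | target

Total step count: 17. Longest linear sequence: 17 (from 1).

Steps most likely to fail

Step 11. Methoxide may add only reversibly in the conjugate sense without attacking the deactivated lactone carbonyl, or the product may be held up as its methanol adduct. The fallback uses known chemistry. It sets out from 17 and comes back at 22. Lactone 17 is reduced with i-Bu2AlH at −78 °C to the lactol F1. The lactol is dehydrated through its mesylate (MsCl, Et3N, CH2Cl2 then warm) to the 2-alkenyl-3,4-dihydro-2H-pyran F2. The enol ether is acylated at C4 with trichloroacetyl chloride and pyridine to the trichloromethyl ketone F3. Haloform-type cleavage with NaOMe in MeOH then gives 22. In this variant the old lactone carbon becomes C19 and the acyl chloride supplies C18.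

Step 12. The boat transition state lies on the face of ring B that carries C17 and C20. Crowding there may let thermal breakdown, or ionisation with loss of stereochemical fidelity, outrun the shift. The fallback closes ring A by an intermolecular [4+2] cycloaddition instead. It sets out from 13 and comes back at 28. Stille coupling of 13 with Bu3SnCH=CH2 (Pd(PPh3)4, LiCl, THF, reflux) gives the 1-vinylcyclohexene diene F4. A Diels–Alder reaction with methacrolein (EtAlCl2, CH2Cl2, −78 °C) should join C2 to C3 and C5 to C4 under the ortho rule of the substituted diene terminus. With the formyl group exo and approach from the α face, this gives the C18 aldehyde F5, and other isomers would have to be separated. Pinnick oxidation (NaClO2, NaH2PO4, 2-methylbut-2-ene, t-BuOH/H2O) then leads to 28.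

Step 8. At the alkenylpalladium centre next to quaternary C9, direct non-carbonylative coupling or reduction may compete with CO insertion. The fallback reverses the roles of the partners. It sets out from 13 and comes back at 15. Stannylation with Me3SnSnMe3 (Pd(PPh3)4, LiCl, THF, reflux) gives the alkenylstannane F6. This is acylated with ethyl 5-chloro-5-oxopentanoate under PdCl2(PPh3)2 catalysis (Stille acylation, THF, 50 °C) to give 15.

Further compounds
F1 | step 11 | (6S)-6-RB-oxan-2-ol (anomers) | CC(C)(C)[Si](C)(C)OC/C=C(\C)CC[C@]1(C)C(=CCC[C@H]1C)[C@@H]2CCCC(O)O2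
F2 | step 11 | (2S)-2-RB-3,4-dihydro-2H-pyran | CC(C)(C)[Si](C)(C)OC/C=C(\C)CC[C@]1(C)C(=CCC[C@H]1C)[C@@H]2CCC=CO2
F3 | step 11 | 2,2,2-trichloro-1-[(2S)-2-RB-3,4-dihydro-2H-pyran-5-yl]ethan-1-one | CC(C)(C)[Si](C)(C)OC/C=C(\C)CC[C@]1(C)C(=CCC[C@H]1C)[C@@H]2CCC(C(=O)C(Cl)(Cl)Cl)=CO2
F4 | step 12 | RB-ethene (1-vinylcyclohexene diene) | CC(C)(C)[Si](C)(C)OC/C=C(\C)CC[C@]1(C)C(C=C)=CCC[C@H]1C
F5 | step 12 | (4S,5S,8R,9S,13E)-15-(tert-butyldimethylsilyloxy)-ent-halima-1(10),13-dien-18-al | CC(C)(C)[Si](C)(C)OC/C=C(\C)CC[C@]1(C)C2=CCC[C@](C)(C=O)[C@H]2CC[C@H]1C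
F6 | step 8 | RB-trimethylstannane | CC(C)(C)[Si](C)(C)OC/C=C(\C)CC[C@]1(C)C([Sn](C)(C)C)=CCC[C@H]1C
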